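**Plan**

- Cuts, in retrosynthetic order: the C11–O aryl ether; C9–C11 (a [2,3] shift from an oxygen on C7); C3–O (hydride opening of a 2,3-epoxide); ring A at C1–C2 and at C3–C4 (a cis-CH=CH unit taken out); C10–C1 and C10–CH3 (enolate alkylations), back to (S)-carvone.
- Forward: ring B is bought as (S)-carvone and C10 is made quaternary. Ring A is then closed in one flask by palladium, which stitches cis-1,2-dichloroethene between C1 (Negishi coupling) and C4 (6-exo reductive Heck). Ring B is transposed, C11 is added, and scopoletin is attached last, without protecting groups.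
- Enabling feature: C1 and C4 hang on the neighbouring ring B carbons C10 and C5. C1 is a neopentyl CH2 with no beta-hydrogen. C4 is the internal carbon of carvone's isopropenyl group, whose CH2 end becomes the second methyl on C4 when formate reduces the neopentylpalladium.
- Stereochemistry: C5 is bought with (S)-carvone. C10 comes from alkylation anti to the isopropenyl group, which gives the trans ring fusion. C3 and C9 both come from epoxidations on the H5 face, relayed by trans-diaxial hydride opening (axial 3-OH) and by a suprafacial [2,3] shift (C11 anti to the C10 methyl).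

Key step: step 3

Remark: drimane numbering is used for the decalin (ring A = C1–C5 with C10; ring B = C5–C10; C11 = the CH2O carbon on C9; C6 of the carvone-numbered monocycles becomes C10). "H5 face" means the face of the decalin that carries the ring-fusion hydrogen on C5, opposite to the angular C10 methyl.

**Step 1**
Reactants: 1 (S)-carvone
Product: 2 (5S,6R)-2,6-dimethyl-5-(prop-1-en-2-yl)cyclohex-2-en-1-one (trans-6-methylcarvone; its C6 epimer may accompany it)
Conditions: LiN(i-Pr)2, THF, −78 °C; then MeI, −78 to 0 °C
Reagents that add atoms: iodomethane, CI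
Why: Kinetic deprotonation at C6 (the future C10) and SN2 methylation of the lithium enolate (enolate alkylation) should give the 6-methyl ketone; the new centre is planarised again in step 2, so its configuration does not matter.

**Step 2**
Reactants: 2 (5S,6R)-2,6-dimethyl-5-(prop-1-en-2-yl)cyclohex-2-en-1-one
Product: 3 (5R,6R)-6-(iodomethyl)-2,6-dimethyl-5-(prop-1-en-2-yl)cyclohex-2-en-1-one
Conditions: LiN(i-Pr)2, THF, −78 °C; then DMPU, CH2I2 (excess), −78 to −20 °C
Reagents that add atoms: diiodomethane, ICI
Why: The regenerated C6 enolate should be alkylated by diiodomethane (enolate alkylation) on the face opposite to the neighbouring isopropenyl group, which puts the iodomethyl group (future C1) trans and the methyl cis to it, as a trans-decalin needs; the quaternary carbon has no alpha-hydrogen, so the beta-iodo ketone cannot eliminate.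

**Step 3**
Reactants: 3 (5R,6R)-6-(iodomethyl)-2,6-dimethyl-5-(prop-1-en-2-yl)cyclohex-2-en-1-one; 4 cis-1,2-dichloroethene
Product: 7 (4aR,8aR)-2,5,5,8a-tetramethyl-4a,5,8,8a-tetrahydronaphthalen-1(4H)-one (trans-fused), via alkylzinc iodide 5 (not isolated), via Z-chloroalkene 6 (not isolated)
Conditions: Zn, LiCl, THF, 40 °C; then 4 (3 equiv), Pd(P(t-Bu)3)2 (5 mol %), THF/NMP, 25 °C; then HCO2Na, 90 °C, same flask
Reagents that add atoms: none
Why: Zinc inserts into the neopentyl C–I bond to give the beta-keto alkylzinc 5, which forges C1–C2 by Negishi coupling with one C–Cl bond of 4 (oxidative addition to zerovalent palladium, transmetalation, reductive elimination with retention of the Z geometry); the remaining alkenyl chloride of 6 then adds to the same catalyst, the alkenylpalladium carbopalladates the isopropenyl group at its internal carbon to forge C3–C4, and formate delivers hydride to the neopentylpalladium so that the former CH2 terminus becomes the second methyl on C4. The closest known reaction types are the mono-coupling of cis-1,2-dichloroethene with organozinc reagents and the intramolecular reductive Heck reaction. Ring A closes in the 6-exo-trig mode. No new stereocentre arises (C4 ends with two methyls), and the trans ring fusion follows from the trans relation of the C1 arm on C10 and the isopropenyl group on C5 set in steps 1 and 2. The step needs mono-coupling of 4 (secured by its excess and by the lower reactivity of chloroalkene 6 at 25 °C), exo insertion (normal for six-ring carbopalladation) and reduction of the alkylpalladium in preference to elimination (secured by the absence of beta-hydrogen on quaternary C4 and by formate); the enone is not a partner for either organometallic.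

**Step 4**
Reactants: 7 (4aR,8aR)-2,5,5,8a-tetramethyl-4a,5,8,8a-tetrahydronaphthalen-1(4H)-one
Product: 8 2,3-epoxide of 7 with the epoxide oxygen on the H5 face
Conditions: mCPBA, NaHCO3, CH2Cl2, 0 °C
Reagents that add atoms: 3-chloroperoxybenzoic acid, O=C(OO)c1cccc(Cl)c1
Why: Prilezhaev epoxidation with the electrophilic peracid should take the isolated cis C2=C3 alkene and leave the electron-poor enone alkene, and oxygen should arrive on the H5 face because the other face is screened by the axial C10 methyl and the axial C4 methyl.

**Step 5**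
Reactants: 8 2,3-epoxide of 7
Product: 9 2,3:7,8-bisepoxy-9-ketone with both epoxide oxygens on the H5 face
Conditions: 30% H2O2, NaOH (aq), MeOH, 0 °C
Reagents that add atoms: hydrogen peroxide, OO
Why: Weitz–Scheffer nucleophilic epoxidation: hydroperoxide should add axially to C7 of the enone on the face of the axial H5 (anti to the C5–C4 bond, as in the epoxidation of carvone itself) and close to the cis 7,8-epoxy ketone, while the ring A epoxide is inert to base.

**Step 6**
Reactants: 9 2,3:7,8-bisepoxy-9-ketone
Product: 11 2,3-epoxy-8(9)-en-7-ol with the C7 hydroxyl on the H5 face, via epoxy hydrazone 10 (not isolated)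
Conditions: N2H4·H2O, AcOH (cat.), MeOH, 0 °C to rt
Reagents that add atoms: none
Why: Wharton transposition: the hydrazone 10 should open the 7,8-epoxide and lose dinitrogen to give the C8=C9 alkene and the C7 alcohol; the C7–O bond is not touched, so the hydroxyl stays pseudo-axial on the H5 face.

**Step 7**
Reactants: 11 2,3-epoxy-8(9)-en-7-ol
Product: 12 (tributylstannyl)methyl ether of 11
Conditions: KH, 18-crown-6, THF, 0 °C; then Bu3SnCH2I
Reagents that add atoms: tributyl(iodomethyl)stannane, CCCC[Sn](CCCC)(CCCC)CI
Why: Williamson etherification of the only hydroxyl with the reactive alpha-stannyl iodide should give the ether needed for the [2,3]-Wittig rearrangement; the hindered ring A epoxide is inert to the alkoxide at 0 °C.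

**Step 8**
Reactants: 12 (tributylstannyl)methyl ether of 11
Product: 14 2,3-epoxy-7-en-11-ol (hydroxymethyl C11 on C9 on the H5 face), via alkoxymethyllithium 13 (not isolated)
Conditions: n-BuLi, THF, −78 °C; then H2O
Reagents that add atoms: none
Why: Tin–lithium exchange gives the alkoxymethyllithium 13, whose [2,3]-Wittig rearrangement (Still variant) should move the CH2O unit suprafacially from the pseudo-axial C7 oxygen to C9 on the same face and shift the alkene to C7=C8, which sets C11 cis to H5 and trans to the C10 methyl as in the target.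

**Step 9**
Reactants: 14 2,3-epoxy-7-en-11-ol
Product: 15 (2S,4aR,5S,8aS)-5-(hydroxymethyl)-1,1,4a,6-tetramethyl-1,2,3,4,4a,5,8,8a-octahydronaphthalen-2-ol
Conditions: LiAlH4, THF, reflux; then aqueous work-up
Reagents that add atoms: none
Why: Hydride should open the epoxide at C2, the only accessible carbon (C3 is neopentyl), in the trans-diaxial sense (Fürst–Plattner), so the oxygen stays on C3 as the axial alcohol on the H5 face, the configuration of the target; nothing else in 14 is reducible.

**Step 10**
Reactants: 15 (2S,4aR,5S,8aS)-5-(hydroxymethyl)-1,1,4a,6-tetramethyl-1,2,3,4,4a,5,8,8a-octahydronaphthalen-2-ol; 16 scopoletin (7-hydroxy-6-methoxy-2H-chromen-2-one)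
Product: 17 7-{[(1S,4aS,6S,8aR)-6-hydroxy-2,5,5,8a-tetramethyl-1,4,4a,5,6,7,8,8a-octahydronaphthalen-1-yl]methoxy}-6-methoxy-2H-chromen-2-one (CNP0218138.1)
Conditions: PPh3, DIAD, THF, 0 °C to rt
Reagents that add atoms: none
Why: Mitsunobu etherification: the acidic phenol of scopoletin should displace the activated primary C11 oxygen by SN2, while the axial C3 hydroxyl next to the gem-dimethyl carbon is too hindered to be activated, so no protecting group is needed.

**Compound list**

1 | (S)-(+)-carvone, (5S)-2-methyl-5-(prop-1-en-2-yl)cyclohex-2-en-1-one | CC1=CC[C@@H](CC1=O)C(C)=C | starting material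
2 | (5S,6R)-2,6-dimethyl-5-(prop-1-en-2-yl)cyclohex-2-en-1-one (major trans epimer shown) | O=C1C(C)=CC[C@H](C(C)=C)[C@H]1C | intermediate
3 | (5R,6R)-6-(iodomethyl)-2,6-dimethyl-5-(prop-1-en-2-yl)cyclohex-2-en-1-one (CH2I trans to isopropenyl) | O=C1C(C)=CC[C@H](C(C)=C)[C@@]1(C)CI | intermediate
4 | cis-1,2-dichloroethene | Cl/C=C\Cl | starting material
5 | alkylzinc iodide from 3 (CH2ZnI in place of CH2I, configuration as in 3) | O=C1C(C)=CC[C@H](C(C)=C)[C@@]1(C)C[Zn]I | intermediate
6 | (5R,6R)-6-[(2Z)-3-chloroprop-2-en-1-yl]-2,6-dimethyl-5-(prop-1-en-2-yl)cyclohex-2-en-1-one | O=C1C(C)=CC[C@H](C(C)=C)[C@@]1(C)C/C=C\Cl | intermediate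
7 | (4aR,8aR)-2,5,5,8a-tetramethyl-4a,5,8,8a-tetrahydronaphthalen-1(4H)-one (trans-fused; C9 ketone, C7=C8 and C2=C3 alkenes in drimane numbering) | O=C1C(C)=CC[C@@H]2C(C)(C)C=CC[C@]21C | intermediate
8 | 2,3-epoxide of 7, epoxide oxygen on the H5 face | O=C1C(C)=CC[C@@H]2C(C)(C)[C@H]3O[C@H]3C[C@]21C | intermediate
9 | 2,3:7,8-bisepoxy-9-ketone, both epoxide oxygens on the H5 face | O=C1[C@@]3(C)O[C@H]3C[C@@H]2C(C)(C)[C@H]4O[C@H]4C[C@]21C | intermediate
10 | hydrazone of 9 at C9 | NN=C1[C@@]3(C)O[C@H]3C[C@@H]2C(C)(C)[C@H]4O[C@H]4C[C@]21C | intermediate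
11 | 2,3-epoxy-8(9)-en-7-ol, C7 hydroxyl on the H5 face | C1=C(C)[C@@H](O)C[C@@H]2C(C)(C)[C@H]3O[C@H]3C[C@]21C | intermediate
12 | (tributylstannyl)methyl ether of 11 | C1=C(C)[C@@H](OC[Sn](CCCC)(CCCC)CCCC)C[C@@H]2C(C)(C)[C@H]3O[C@H]3C[C@]21C | intermediate
13 | alkoxymethyllithium from 12 (CH2Li in place of CH2SnBu3) | C1=C(C)[C@@H](OC[Li])C[C@@H]2C(C)(C)[C@H]3O[C@H]3C[C@]21C | intermediate
14 | 2,3-epoxy-7-en-11-ol, C11 on C9 on the H5 face (trans to the C10 methyl) | OC[C@H]1C(C)=CC[C@@H]2C(C)(C)[C@H]3O[C@H]3C[C@]21C | intermediate
15 | (2S,4aR,5S,8aS)-5-(hydroxymethyl)-1,1,4a,6-tetramethyl-1,2,3,4,4a,5,8,8a-octahydronaphthalen-2-ol | OC[C@H]1C(C)=CC[C@@H]2C(C)(C)[C@@H](O)CC[C@]21C | intermediate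
16 | scopoletin, 7-hydroxy-6-methoxy-2H-chromen-2-one | COc1cc2ccc(=O)oc2cc1O | starting material
17 | 7-{[(1S,4aS,6S,8aR)-6-hydroxy-2,5,5,8a-tetramethyl-1,4,4a,5,6,7,8,8a-octahydronaphthalen-1-yl]methoxy}-6-methoxy-2H-chromen-2-one | COc1cc2ccc(=O)oc2cc1OC[C@H]1C(C)=CC[C@@H]2C(C)(C)[C@@H](O)CC[C@]21C | target

**Step count and risks**

Total step count: 10. Longest linear sequence: 10 steps (1 to 17).

Steps most likely to fail:

1. Step 3. What may go wrong: slow zinc insertion or slow transmetalation at the neopentyl carbon, hydrodechlorination of the chloroalkene before it cyclises, or ring-expanding rearrangement of the neopentylpalladium before hydride capture. The fallback builds C10–C1 by enolate alkylation and C3–C4 by radical addition to a carbonyl. It sets out from 2: LiN(i-Pr)2 and allyl bromide should give the 6-allyl ketone F1 (allyl trans to isopropenyl). Hydroboration of the monosubstituted alkene with disiamylborane and oxidation of the borane with pyridinium chlorochromate should give the aldehyde F2. Fe(acac)3 and PhSiH3 in EtOH at 60 °C (hydrogen-atom transfer to the isopropenyl group, 6-exo addition of the tertiary radical to the aldehyde) should give the ring A alcohol F3 as a mixture of C3 epimers. Burgess reagent in benzene at 80 °C (syn elimination, possible only toward C2 because C4 is quaternary) returns to the route at 7.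

2. Step 8. What may go wrong: [1,2]-shift or simple protonation of the alkoxymethyllithium instead of delivery to C9, which adjoins the quaternary C10. The fallback sets out from 11: phenyl isocyanate with Et3N should give the N-phenylcarbamate F4. Deprotonation with MeLi, complexation with CuI and addition of (i-PrO)Me2SiCH2MgCl should transfer the silylmethyl group to C9 on the face of the carbamate (directed syn SN2' substitution), giving the silane F5 with the C7=C8 alkene. Tamao oxidation (H2O2, KF, KHCO3) returns to the route at 14.

3. Step 6. What may go wrong: slow hydrazone formation at the carbonyl flanked by quaternary C10 and the methyl-bearing epoxide carbon, so that attack of hydrazine on the epoxides competes. The fallback sets out from 9: NaBH4 in MeOH at 0 °C should give the epoxy alcohol F6 (either C9 epimer serves). 1,1'-Thiocarbonyldiimidazole with DMAP should give the thiocarbonyl imidazolide F7. Bu3SnH and AIBN in toluene at 80 °C should generate the C9 radical, which opens the neighbouring epoxide at the C8–O bond; the C7 alkoxyl radical takes hydrogen from the stannane and the route is rejoined at 11 with C7 unchanged.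

**Further compounds**

F1 | step 3 | 6-allyl-2,6-dimethyl-5-(prop-1-en-2-yl)cyclohex-2-en-1-one, allyl trans to isopropenyl | O=C1C(C)=CC[C@H](C(C)=C)[C@@]1(C)CC=C
F2 | step 3 | 3-[1,3-dimethyl-2-oxo-6-(prop-1-en-2-yl)cyclohex-3-en-1-yl]propanal, configuration as in F1 | O=C1C(C)=CC[C@H](C(C)=C)[C@@]1(C)CCC=O
F3 | step 3 | 6-hydroxy-2,5,5,8a-tetramethyl-4a,5,6,7,8,8a-hexahydronaphthalen-1(4H)-one, trans-fused, mixture of carbinol epimers | O=C1C(C)=CC[C@@H]2C(C)(C)C(O)CC[C@]21C
F4 | step 8 | N-phenylcarbamate of 11 | C1=C(C)[C@@H](OC(=O)Nc3ccccc3)C[C@@H]2C(C)(C)[C@H]4O[C@H]4C[C@]21C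
F5 | step 8 | [isopropoxy(dimethyl)silyl]methyl analogue of 14 (Si in place of the C11 hydroxyl) | CC(C)O[Si](C)(C)C[C@H]1C(C)=CC[C@@H]2C(C)(C)[C@H]3O[C@H]3C[C@]21C
F6 | step 6 | 2,3:7,8-bisepoxy-9-ol from 9 | OC1[C@@]3(C)O[C@H]3C[C@@H]2C(C)(C)[C@H]4O[C@H]4C[C@]21C
F7 | step 6 | O-ester of F6 with imidazole-1-carbothioic acid | S=C(OC1[C@@]3(C)O[C@H]3C[C@@H]2C(C)(C)[C@H]4O[C@H]4C[C@]21C)n1ccnc1
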